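**Retrosynthetic overview**

1. The target is a trans-α,β-dibenzyl-γ-butyrolactone; its α-benzyl arene is a trans-2-aryl-3-(hydroxymethyl)dihydrobenzofuran and its β-benzyl arene carries an anti-1,2-diarylpropane-1,3-diol. The last disconnection cuts the lactone C2–C3 bond (carbonyl carbon to α-carbon) together with the adjacent exocyclic CH2–aryl bond, giving a homoallylic caesium oxalate (ring B, open diol unit, C4 stereocentre) and a 5-bromodihydrobenzofuran.
2. Enabling feature: in the lactone ring O1–C2(=O)–C3–C4–C5, C3 carries one exocyclic CH2 bound to C5 of the benzofuran benzene ring. C2 can therefore arrive as an alkoxycarbonyl radical tethered by O1–C5–C4 to a vinyl group (C3 plus its CH2) and close 5-exo, while nickel delivers the arene to the exocyclic carbon. C4 steers C3, and C3 is enolisable, so both C3 epimers converge on the trans lactone.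
3. Both aryl–C3 units come from one (4S)-N-arylacetyl oxazolidinone and O-silyl vanillin. A boron syn-aldol followed by acid cyclisation gives the (2S,3R)-dihydrobenzofuran bromide; a magnesium-catalysed anti-aldol gives the (1S,2S)-diol unit, whose aryl bromide is homologated to a benzylic bromide.
4. The C4 stereocentre comes from deconjugative Evans alkylation of a (4R)-N-crotonyl oxazolidinone with that benzylic bromide, then reduction to the (R)-2-substituted but-3-en-1-ol and oxalate formation.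
5. Ring order: the dihydrofuran ring first (step 8), the γ-lactone last (step 19); one global desilylation (step 20) ends the route.

Key step: step 19

Remark on the chemistry: TBS = tert-butyldimethylsilyl and TBSO = its silyl ether oxygen; the facial sense of step 10 is assumed to follow the chelated magnesium Z-enolate model (aldehyde anti to the auxiliary benzyl group).

**Route**

Step 1
Reactants: 1 5-bromo-2-hydroxy-3-methoxybenzaldehyde
Product: 2 5-bromo-3-methoxy-2-(TBSO)benzaldehyde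
Conditions: TBSCl, imidazole, DMF, 23 °C
Reagents that add atoms: tert-butyldimethylsilyl chloride, CC(C)(C)[Si](C)(C)Cl
Why: Imidazole-mediated O-silylation of the phenol masks the acidic OH for the ylide and enolate chemistry that follows; no stereocentre is involved.

Step 2
Reactants: 2 5-bromo-3-methoxy-2-(TBSO)benzaldehyde
Product: 3 tert-butyl[4-bromo-2-methoxy-6-(2-methoxyethenyl)phenoxy]dimethylsilane (E/Z mixture)
Conditions: Ph3P(CH2OMe)Cl, KN(SiMe3)2, THF, 0 → 23 °C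
Reagents that add atoms: (methoxymethyl)triphenylphosphonium chloride, COC[P+](c1ccccc1)(c1ccccc1)c1ccccc1.[Cl-]
Why: Wittig methoxymethylenation of the aldehyde with a non-nucleophilic amide base gives the enol ether as a one-carbon homologation handle, the alkene geometry being irrelevant.

Step 3
Reactants: 3 enol ether (E/Z mixture)
Product: 5 [5-bromo-3-methoxy-2-(TBSO)phenyl]acetic acid, via arylacetaldehyde 4 (not isolated)
Conditions: aq. HCO2H, CH2Cl2, 23 °C; then NaClO2, NaH2PO4, 2-methylbut-2-ene, t-BuOH/THF/H2O, 0 → 23 °C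
Reagents that add atoms: water, O; sodium chlorite, [Na+].[O-]Cl=O
Why: Acidic enol-ether hydrolysis unmasks the sensitive arylacetaldehyde, which is oxidised at once by Pinnick oxidation (the alkene scavenger protects the electron-rich arene from hypochlorite), and the aryl silyl ether tolerates both mild acids.

Step 4
Reactants: 5 [5-bromo-3-methoxy-2-(TBSO)phenyl]acetic acid; 6 (4S)-4-benzyl-1,3-oxazolidin-2-one
Product: 8 (4S)-4-benzyl-3-{[5-bromo-3-methoxy-2-(TBSO)phenyl]acetyl}-1,3-oxazolidin-2-one, via pivalic mixed anhydride 7 (not isolated)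
Conditions: t-BuCOCl, Et3N, THF, −20 °C; then 6, LiCl, −20 → 23 °C
Reagents that add atoms: none
Why: N-acylation of the Evans oxazolidinone through the mixed pivalic anhydride occurs at the less hindered arylacetyl carbonyl under LiCl/Et3N activation and leaves the auxiliary stereocentre untouched.

Step 5
Reactants: 9 4-hydroxy-3-methoxybenzaldehyde (vanillin)
Product: 10 3-methoxy-4-(TBSO)benzaldehyde
Conditions: TBSCl, imidazole, DMF, 23 °C
Reagents that add atoms: tert-butyldimethylsilyl chloride, CC(C)(C)[Si](C)(C)Cl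
Why: Imidazole-mediated phenol silylation provides the non-enolisable aldehyde partner for both aldol reactions.

Step 6
Reactants: 8 (4S)-N-arylacetyl oxazolidinone; 10 3-methoxy-4-(TBSO)benzaldehyde
Product: 11 (4S)-4-benzyl-3-{(2S,3S)-2-[5-bromo-3-methoxy-2-(TBSO)phenyl]-3-hydroxy-3-[3-methoxy-4-(TBSO)phenyl]propanoyl}-1,3-oxazolidin-2-one
Conditions: Bu2BOTf, i-Pr2NEt, CH2Cl2, −78 → 0 °C; then 10, −78 → 0 °C; pH 7 buffer, MeOH, H2O2, 0 °C
Reagents that add atoms: none
Why: Evans boron syn-aldol reaction, in which the Z-boron enolate reacts through a closed Zimmerman–Traxler chair with the aldehyde approaching opposite the auxiliary benzyl group, should set C2 (S) and C3 (S) together.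

Step 7
Reactants: 11 syn-aldol adduct
Product: 12 (1S,2R)-2-[5-bromo-3-methoxy-2-(TBSO)phenyl]-1-[3-methoxy-4-(TBSO)phenyl]propane-1,3-diol
Conditions: LiBH4, THF/MeOH, 0 °C
Reagents that add atoms: none
Why: Reductive cleavage of the imide by hydride attack at the exocyclic acyl carbonyl releases the 1,3-diol and the auxiliary without touching stereocentres, aryl bromide or silyl ethers (the C2 descriptor changes only by priority).

Step 8
Reactants: 12 (1S,2R)-diol
Product: 14 4-[(2S,3R)-5-bromo-3-(hydroxymethyl)-7-methoxy-2,3-dihydro-1-benzofuran-2-yl]-2-methoxyphenol, via tetraol 13 (not isolated)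
Conditions: Bu4NF (2.2 equiv), THF, 0 °C; then TsOH·H2O (3 equiv), 23 °C
Reagents that add atoms: none
Why: Fluoride desilylation frees both phenols and acid then ionises the para-hydroxybenzylic alcohol to a quinone methide/benzylic cation that the ortho phenol of the bromoarene captures (5-exo O-cyclisation, the acid-mediated phenylcoumaran-forming dehydration); C3 is untouched and the reversible closure should place the C2 aryl trans to the C3 hydroxymethyl group, giving (2S,3R).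

Step 9
Reactants: 14 dihydrobenzofuran phenol-alcohol
Product: 15 (2S,3R)-5-bromo-7-methoxy-2-[3-methoxy-4-(TBSO)phenyl]-3-[(TBSO)methyl]-2,3-dihydro-1-benzofuran
Conditions: TBSCl (2.5 equiv), imidazole, DMF, 23 °C
Reagents that add atoms: tert-butyldimethylsilyl chloride, CC(C)(C)[Si](C)(C)Cl
Why: Imidazole-mediated silylation of the phenol and the primary alcohol gives the fully masked aryl bromide for the coupling.

Step 10
Reactants: 8 (4S)-N-arylacetyl oxazolidinone; 10 3-methoxy-4-(TBSO)benzaldehyde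
Product: 17 (4S)-4-benzyl-3-{(2R,3S)-2-[5-bromo-3-methoxy-2-(TBSO)phenyl]-3-hydroxy-3-[3-methoxy-4-(TBSO)phenyl]propanoyl}-1,3-oxazolidin-2-one, via O-trimethylsilyl ether 16 (not isolated)
Conditions: MgCl2 (0.2 equiv), Et3N, Me3SiCl, EtOAc, 23 °C; then 1 M aq. HCl/THF, 0 °C
Reagents that add atoms: none
Why: Magnesium-halide-catalysed Evans anti-aldol reaction (soft enolisation, silyl trapping of the aldolate), in which the chelated Z-enolate is attacked by the non-enolisable aldehyde anti to the auxiliary benzyl group through a boat-like transition state, should set C2 (R) and C3 (S), and brief dilute acid then removes the labile trimethylsilyl ether.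

Step 11
Reactants: 17 anti-aldol adduct
Product: 18 (1S,2S)-2-[5-bromo-3-methoxy-2-(TBSO)phenyl]-1-[3-methoxy-4-(TBSO)phenyl]propane-1,3-diol
Conditions: LiBH4, THF/MeOH, 0 °C
Reagents that add atoms: none
Why: Reductive imide cleavage by LiBH4 gives the anti-configured 1,3-diol and returns the auxiliary, the stereocentres being unaffected.

Step 12
Reactants: 18 (1S,2S)-diol
Product: 19 (1S,2S)-2-[5-bromo-3-methoxy-2-(TBSO)phenyl]-1-[3-methoxy-4-(TBSO)phenyl]-1,3-bis(TBSO)propane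
Conditions: TBSOTf (2.5 equiv), 2,6-lutidine, CH2Cl2, −78 → 0 °C
Reagents that add atoms: tert-butyldimethylsilyl trifluoromethanesulfonate, CC(C)(C)[Si](C)(C)OS(=O)(=O)C(F)(F)F
Why: Silyl triflate with a hindered pyridine base silylates the primary and the hindered benzylic secondary alcohol without ionising the benzylic position.

Step 13
Reactants: 19 tetrakis-silyl aryl bromide
Product: 21 [3-{(1S,2S)-1,3-bis(TBSO)-1-[3-methoxy-4-(TBSO)phenyl]propan-2-yl}-5-methoxy-4-(TBSO)phenyl]methanol, via aldehyde 20 (not isolated)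
Conditions: n-BuLi, THF, −78 °C; DMF, −78 → 0 °C; then NaBH4, MeOH, 0 °C
Reagents that add atoms: N,N-dimethylformamide, CN(C)C=O
Why: Bromine–lithium exchange at low temperature, formylation with DMF and borohydride reduction in the same flask (Bouveault-type formylation–reduction) convert the aryl bromide into the benzylic alcohol while silyl ethers stay intact.

Step 14
Reactants: 21 benzylic alcohol
Product: 22 (1S,2S)-2-[5-(bromomethyl)-3-methoxy-2-(TBSO)phenyl]-1-[3-methoxy-4-(TBSO)phenyl]-1,3-bis(TBSO)propane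
Conditions: CBr4, PPh3, CH2Cl2, 0 °C
Reagents that add atoms: carbon tetrabromide, BrC(Br)(Br)Br
Why: Appel bromination converts the primary benzylic alcohol into the bromide under neutral conditions that the silyl ethers tolerate.

Step 15
Reactants: 23 (4R)-4-benzyl-1,3-oxazolidin-2-one
Product: 24 (4R)-4-benzyl-3-[(2E)-but-2-enoyl]-1,3-oxazolidin-2-one
Conditions: n-BuLi, THF, −78 °C; then (E)-but-2-enoyl chloride, −78 → 0 °C
Reagents that add atoms: (E)-but-2-enoyl chloride, C/C=C/C(Cl)=O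
Why: N-acylation of the lithiated oxazolidinone with the acid chloride gives the crotonyl imide.

Step 16
Reactants: 24 (4R)-N-crotonyl oxazolidinone; 22 benzylic bromide
Product: 25 (4R)-4-benzyl-3-[(2R)-2-{[3-{(1S,2S)-1,3-bis(TBSO)-1-[3-methoxy-4-(TBSO)phenyl]propan-2-yl}-5-methoxy-4-(TBSO)phenyl]methyl}but-3-enoyl]-1,3-oxazolidin-2-one
Conditions: NaN(SiMe3)2, THF, −78 °C; then 22, −78 → −30 °C; AcOH quench at −78 °C
Reagents that add atoms: none
Why: Deconjugative Evans alkylation, in which γ-deprotonation gives the chelated sodium Z-dienolate that is alkylated at the α-carbon on the face opposite the auxiliary benzyl group, should set the (R) vinyl-bearing stereocentre, and the cold acidic quench avoids reconjugation.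

Step 17
Reactants: 25 α-alkylated β,γ-unsaturated imide
Product: 26 (2R)-2-{[3-{(1S,2S)-1,3-bis(TBSO)-1-[3-methoxy-4-(TBSO)phenyl]propan-2-yl}-5-methoxy-4-(TBSO)phenyl]methyl}but-3-en-1-ol
Conditions: LiBH4, THF/MeOH, 0 °C
Reagents that add atoms: none
Why: Reductive removal of the auxiliary by LiBH4 gives the homoallylic alcohol without isomerising the terminal alkene or touching the stereocentre.

Step 18
Reactants: 26 homoallylic alcohol
Product: 28 caesium (2R)-2-(arylmethyl)but-3-en-1-yl oxalate (caesium salt of the hydrogen oxalate of 26), via methyl oxalate 27 (not isolated)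
Conditions: MeO2CCOCl, Et3N, DMAP (cat.), CH2Cl2, 0 °C; then CsOH·H2O (1.0 equiv), THF/H2O, 0 °C
Reagents that add atoms: methyl chlorooxoacetate, COC(=O)C(Cl)=O; caesium hydroxide, [Cs+].[OH-]
Why: O-acylation of the primary alcohol followed by hydrolysis of the highly electrophilic methyl oxalate ester with exactly one equivalent of hydroxide (the standard preparation of photoredox-active alkyl oxalate salts) leaves the aryl silyl ethers intact.

Step 19
Reactants: 28 homoallylic caesium oxalate; 15 aryl bromide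
Product: 30 hexakis-TBS ether of the target with the (3R,4R)-trans lactone, via cis-lactone epimer 29 (not isolated)
Conditions: Ir[dF(CF3)ppy]2(dtbbpy)PF6 (2 mol%), NiBr2(dme) (10 mol%), 4,4'-di-tert-butyl-2,2'-bipyridine (15 mol%), 1,4-dioxane/DMSO (4:1), blue LEDs (450 nm), 30 °C; then DBU (0.5 equiv), PhMe, 60 °C
Reagents that add atoms: none
Why: The photoexcited trivalent iridium complex oxidises the oxalate carboxylate of 28, loss of CO2 leaves a primary alkoxycarbonyl radical that adds 5-exo-trig to the vinyl group (forming the lactone C2–C3 bond), and the resulting primary alkyl radical is intercepted by the aryl–nickel bromide formed from 15 and zerovalent nickel, so that reductive elimination from trivalent nickel forges the CH2–aryl bond while the reduced iridium complex returns monovalent nickel to the zerovalent state. The closest known reaction type is the photoredox/nickel alkoxycarbonyl-radical cyclisation–arylation cascade of homoallylic caesium oxalates with aryl halides, here applied to a primary oxalate with a stereocentre in the tether. The only ring closed is the γ-lactone, by 5-exo-trig radical closure through the chain O1–C5–C4 that holds the acyl radical next to the alkene. The new stereocentre C3 is controlled by C4: in the chair-like Beckwith–Houk transition state the C4 arylmethyl group sits pseudo-equatorial and the forming C3–CH2 arm ends up trans to it, and because C3 is the only enolisable centre the DBU treatment should drain the minor cis epimer 29 into the more stable trans lactone, so both epimers converge on (3R,4R). The step needs ring closure to outrun decarboxylation of the acyl radical, its direct capture by nickel (aryl ester formation) and 6-endo closure, and it needs aryl transfer to outrun hydrogen abstraction by the cyclised radical; the primary O-alkyl group (slow loss of the second CO2), the unhindered monosubstituted alkene, the low stationary nickel concentration and the inertness of silyl ethers and the dihydrobenzofuran towards zerovalent nickel are what should secure this.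

Step 20
Reactants: 30 hexakis-TBS ether
Product: 31 CNP0199264.2, (3R,4R)-4-{[3-[(1S,2S)-1,3-dihydroxy-1-(4-hydroxy-3-methoxyphenyl)propan-2-yl]-4-hydroxy-5-methoxyphenyl]methyl}-3-{[(2S,3R)-2-(4-hydroxy-3-methoxyphenyl)-3-(hydroxymethyl)-7-methoxy-2,3-dihydro-1-benzofuran-5-yl]methyl}oxolan-2-one
Conditions: Bu4NF (10 equiv), AcOH (5 equiv), THF, 0 → 23 °C
Reagents that add atoms: none
Why: Fluoride-mediated global desilylation (Si–F bond formation) should remove three aryl, two primary and one benzylic silyl ether under acetate buffering, which avoids acid that would ionise the para-hydroxybenzylic alcohol, and no stereocentre is touched.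

**Compound list**

1 | 5-bromo-2-hydroxy-3-methoxybenzaldehyde | COc1cc(Br)cc(C=O)c1O | starting material
2 | 5-bromo-3-methoxy-2-(TBSO)benzaldehyde | COc1cc(Br)cc(C=O)c1O[Si](C)(C)C(C)(C)C | intermediate
3 | tert-butyl[4-bromo-2-methoxy-6-(2-methoxyethenyl)phenoxy]dimethylsilane (E/Z mixture) | COC=Cc1cc(Br)cc(OC)c1O[Si](C)(C)C(C)(C)C | intermediate
4 | [5-bromo-3-methoxy-2-(TBSO)phenyl]acetaldehyde | O=CCc1cc(Br)cc(OC)c1O[Si](C)(C)C(C)(C)C | intermediate (not isolated)
5 | [5-bromo-3-methoxy-2-(TBSO)phenyl]acetic acid | OC(=O)Cc1cc(Br)cc(OC)c1O[Si](C)(C)C(C)(C)C | intermediate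
6 | (4S)-4-benzyl-1,3-oxazolidin-2-one | O=C1N[C@@H](Cc2ccccc2)CO1 | starting material
7 | [5-bromo-3-methoxy-2-(TBSO)phenyl]acetic pivalic anhydride | CC(C)(C)C(=O)OC(=O)Cc1cc(Br)cc(OC)c1O[Si](C)(C)C(C)(C)C | intermediate (not isolated)
8 | (4S)-4-benzyl-3-{[5-bromo-3-methoxy-2-(TBSO)phenyl]acetyl}-1,3-oxazolidin-2-one | O=C(Cc1cc(Br)cc(OC)c1O[Si](C)(C)C(C)(C)C)N1C(=O)OC[C@@H]1Cc1ccccc1 | intermediate
9 | 4-hydroxy-3-methoxybenzaldehyde (vanillin) | COc1cc(C=O)ccc1O | starting material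
10 | 3-methoxy-4-(TBSO)benzaldehyde | COc1cc(C=O)ccc1O[Si](C)(C)C(C)(C)C | intermediate
11 | (4S)-4-benzyl-3-{(2S,3S)-2-[5-bromo-3-methoxy-2-(TBSO)phenyl]-3-hydroxy-3-[3-methoxy-4-(TBSO)phenyl]propanoyl}-1,3-oxazolidin-2-one | O=C(N1C(=O)OC[C@@H]1Cc1ccccc1)[C@@H](c1cc(Br)cc(OC)c1O[Si](C)(C)C(C)(C)C)[C@H](O)c1ccc(O[Si](C)(C)C(C)(C)C)c(OC)c1 | intermediate
12 | (1S,2R)-2-[5-bromo-3-methoxy-2-(TBSO)phenyl]-1-[3-methoxy-4-(TBSO)phenyl]propane-1,3-diol | OC[C@@H](c1cc(Br)cc(OC)c1O[Si](C)(C)C(C)(C)C)[C@H](O)c1ccc(O[Si](C)(C)C(C)(C)C)c(OC)c1 | intermediate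
13 | (1S,2R)-2-(5-bromo-2-hydroxy-3-methoxyphenyl)-1-(4-hydroxy-3-methoxyphenyl)propane-1,3-diol | OC[C@@H](c1cc(Br)cc(OC)c1O)[C@H](O)c1ccc(O)c(OC)c1 | intermediate (not isolated)
14 | 4-[(2S,3R)-5-bromo-3-(hydroxymethyl)-7-methoxy-2,3-dihydro-1-benzofuran-2-yl]-2-methoxyphenol | Brc1cc(OC)c2c(c1)[C@H](CO)[C@@H](c1ccc(O)c(OC)c1)O2 | intermediate
15 | (2S,3R)-5-bromo-7-methoxy-2-[3-methoxy-4-(TBSO)phenyl]-3-[(TBSO)methyl]-2,3-dihydro-1-benzofuran | Brc1cc(OC)c2c(c1)[C@H](CO[Si](C)(C)C(C)(C)C)[C@@H](c1ccc(O[Si](C)(C)C(C)(C)C)c(OC)c1)O2 | intermediate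
16 | (4S)-4-benzyl-3-{(2R,3S)-2-[5-bromo-3-methoxy-2-(TBSO)phenyl]-3-[3-methoxy-4-(TBSO)phenyl]-3-(trimethylsilyloxy)propanoyl}-1,3-oxazolidin-2-one | O=C(N1C(=O)OC[C@@H]1Cc1ccccc1)[C@H](c1cc(Br)cc(OC)c1O[Si](C)(C)C(C)(C)C)[C@H](O[Si](C)(C)C)c1ccc(O[Si](C)(C)C(C)(C)C)c(OC)c1 | intermediate (not isolated)
17 | (4S)-4-benzyl-3-{(2R,3S)-2-[5-bromo-3-methoxy-2-(TBSO)phenyl]-3-hydroxy-3-[3-methoxy-4-(TBSO)phenyl]propanoyl}-1,3-oxazolidin-2-one | O=C(N1C(=O)OC[C@@H]1Cc1ccccc1)[C@H](c1cc(Br)cc(OC)c1O[Si](C)(C)C(C)(C)C)[C@H](O)c1ccc(O[Si](C)(C)C(C)(C)C)c(OC)c1 | intermediate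
18 | (1S,2S)-2-[5-bromo-3-methoxy-2-(TBSO)phenyl]-1-[3-methoxy-4-(TBSO)phenyl]propane-1,3-diol | OC[C@H](c1cc(Br)cc(OC)c1O[Si](C)(C)C(C)(C)C)[C@H](O)c1ccc(O[Si](C)(C)C(C)(C)C)c(OC)c1 | intermediate
19 | (1S,2S)-2-[5-bromo-3-methoxy-2-(TBSO)phenyl]-1-[3-methoxy-4-(TBSO)phenyl]-1,3-bis(TBSO)propane | CC(C)(C)[Si](C)(C)OC[C@H](c1cc(Br)cc(OC)c1O[Si](C)(C)C(C)(C)C)[C@H](O[Si](C)(C)C(C)(C)C)c1ccc(O[Si](C)(C)C(C)(C)C)c(OC)c1 | intermediate
20 | 3-{(1S,2S)-1,3-bis(TBSO)-1-[3-methoxy-4-(TBSO)phenyl]propan-2-yl}-5-methoxy-4-(TBSO)benzaldehyde | CC(C)(C)[Si](C)(C)OC[C@H](c1cc(C=O)cc(OC)c1O[Si](C)(C)C(C)(C)C)[C@H](O[Si](C)(C)C(C)(C)C)c1ccc(O[Si](C)(C)C(C)(C)C)c(OC)c1 | intermediate (not isolated)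
21 | [3-{(1S,2S)-1,3-bis(TBSO)-1-[3-methoxy-4-(TBSO)phenyl]propan-2-yl}-5-methoxy-4-(TBSO)phenyl]methanol | CC(C)(C)[Si](C)(C)OC[C@H](c1cc(CO)cc(OC)c1O[Si](C)(C)C(C)(C)C)[C@H](O[Si](C)(C)C(C)(C)C)c1ccc(O[Si](C)(C)C(C)(C)C)c(OC)c1 | intermediate
22 | (1S,2S)-2-[5-(bromomethyl)-3-methoxy-2-(TBSO)phenyl]-1-[3-methoxy-4-(TBSO)phenyl]-1,3-bis(TBSO)propane | CC(C)(C)[Si](C)(C)OC[C@H](c1cc(CBr)cc(OC)c1O[Si](C)(C)C(C)(C)C)[C@H](O[Si](C)(C)C(C)(C)C)c1ccc(O[Si](C)(C)C(C)(C)C)c(OC)c1 | intermediate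
23 | (4R)-4-benzyl-1,3-oxazolidin-2-one | O=C1N[C@H](Cc2ccccc2)CO1 | starting material
24 | (4R)-4-benzyl-3-[(2E)-but-2-enoyl]-1,3-oxazolidin-2-one | C/C=C/C(=O)N1C(=O)OC[C@H]1Cc1ccccc1 | intermediate
25 | (4R)-4-benzyl-3-[(2R)-2-{[3-{(1S,2S)-1,3-bis(TBSO)-1-[3-methoxy-4-(TBSO)phenyl]propan-2-yl}-5-methoxy-4-(TBSO)phenyl]methyl}but-3-enoyl]-1,3-oxazolidin-2-one | C=C[C@@H](Cc1cc(OC)c(O[Si](C)(C)C(C)(C)C)c(c1)[C@@H](CO[Si](C)(C)C(C)(C)C)[C@H](O[Si](C)(C)C(C)(C)C)c1ccc(O[Si](C)(C)C(C)(C)C)c(OC)c1)C(=O)N1C(=O)OC[C@H]1Cc1ccccc1 | intermediate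
26 | (2R)-2-{[3-{(1S,2S)-1,3-bis(TBSO)-1-[3-methoxy-4-(TBSO)phenyl]propan-2-yl}-5-methoxy-4-(TBSO)phenyl]methyl}but-3-en-1-ol | C=C[C@@H](Cc1cc(OC)c(O[Si](C)(C)C(C)(C)C)c(c1)[C@@H](CO[Si](C)(C)C(C)(C)C)[C@H](O[Si](C)(C)C(C)(C)C)c1ccc(O[Si](C)(C)C(C)(C)C)c(OC)c1)CO | intermediate
27 | methyl (2R)-2-{[3-{(1S,2S)-1,3-bis(TBSO)-1-[3-methoxy-4-(TBSO)phenyl]propan-2-yl}-5-methoxy-4-(TBSO)phenyl]methyl}but-3-en-1-yl oxalate | C=C[C@@H](Cc1cc(OC)c(O[Si](C)(C)C(C)(C)C)c(c1)[C@@H](CO[Si](C)(C)C(C)(C)C)[C@H](O[Si](C)(C)C(C)(C)C)c1ccc(O[Si](C)(C)C(C)(C)C)c(OC)c1)COC(=O)C(=O)OC | intermediate (not isolated)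
28 | caesium (2R)-2-{[3-{(1S,2S)-1,3-bis(TBSO)-1-[3-methoxy-4-(TBSO)phenyl]propan-2-yl}-5-methoxy-4-(TBSO)phenyl]methyl}but-3-en-1-yl oxalate | C=C[C@@H](Cc1cc(OC)c(O[Si](C)(C)C(C)(C)C)c(c1)[C@@H](CO[Si](C)(C)C(C)(C)C)[C@H](O[Si](C)(C)C(C)(C)C)c1ccc(O[Si](C)(C)C(C)(C)C)c(OC)c1)COC(=O)C(=O)[O-].[Cs+] | intermediate
29 | (3S,4R)-cis-lactone epimer of 30 (same substituents, opposite configuration at lactone C3) | COc1cc([C@@H](O[Si](C)(C)C(C)(C)C)[C@H](CO[Si](C)(C)C(C)(C)C)c2cc(C[C@H]3COC(=O)[C@H]3Cc3cc(OC)c4c(c3)[C@H](CO[Si](C)(C)C(C)(C)C)[C@@H](c3ccc(O[Si](C)(C)C(C)(C)C)c(OC)c3)O4)cc(OC)c2O[Si](C)(C)C(C)(C)C)ccc1O[Si](C)(C)C(C)(C)C | intermediate (not isolated)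
30 | (3R,4R)-4-{[3-{(1S,2S)-1,3-bis(TBSO)-1-[3-methoxy-4-(TBSO)phenyl]propan-2-yl}-5-methoxy-4-(TBSO)phenyl]methyl}-3-{[(2S,3R)-7-methoxy-2-[3-methoxy-4-(TBSO)phenyl]-3-[(TBSO)methyl]-2,3-dihydro-1-benzofuran-5-yl]methyl}oxolan-2-one | COc1cc([C@@H](O[Si](C)(C)C(C)(C)C)[C@H](CO[Si](C)(C)C(C)(C)C)c2cc(C[C@H]3COC(=O)[C@@H]3Cc3cc(OC)c4c(c3)[C@H](CO[Si](C)(C)C(C)(C)C)[C@@H](c3ccc(O[Si](C)(C)C(C)(C)C)c(OC)c3)O4)cc(OC)c2O[Si](C)(C)C(C)(C)C)ccc1O[Si](C)(C)C(C)(C)C | intermediate
31 | CNP0199264.2, (3R,4R)-4-{[3-[(1S,2S)-1,3-dihydroxy-1-(4-hydroxy-3-methoxyphenyl)propan-2-yl]-4-hydroxy-5-methoxyphenyl]methyl}-3-{[(2S,3R)-2-(4-hydroxy-3-methoxyphenyl)-3-(hydroxymethyl)-7-methoxy-2,3-dihydro-1-benzofuran-5-yl]methyl}oxolan-2-one | COc1cc([C@@H](O)[C@H](CO)c2cc(C[C@H]3COC(=O)[C@@H]3Cc3cc(OC)c4c(c3)[C@H](CO)[C@@H](c3ccc(O)c(OC)c3)O4)cc(OC)c2O)ccc1O | target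

**Step count and risks**

Total step count: 20. Longest linear sequence: 14 steps (steps 1–4, 10–14 and 16–20).

Steps most likely to fail:

1. Step 19. The acyl radical may be captured by nickel before it cyclises (aryl ester formation), oxidative addition of the electron-rich aryl bromide may be too slow so that the cyclised radical is quenched by hydrogen abstraction, and the electron-rich arenes may be photo-oxidised. The fallback sets out from 26 and 15 and comes back at 30, forming the other bond at the lactone α-carbon by classical enolate chemistry. Hydroboration–oxidation of 26 (9-BBN, THF; NaBO3·4H2O) should give the (2R)-2-(arylmethyl)butane-1,4-diol F1, and oxidative lactonisation at the less hindered primary alcohol (TEMPO, PhI(OAc)2, CH2Cl2) the (4R)-4-(arylmethyl)oxolan-2-one F2. In parallel, 15 is formylated (n-BuLi, THF, −78 °C; DMF) to the dihydrobenzofuran-5-carbaldehyde F3, reduced (NaBH4, MeOH) to the 5-(hydroxymethyl) compound F4 and brominated (CBr4, PPh3) to the 5-(bromomethyl) compound F5. Alkylation of the lithium enolate of F2 (LiN(SiMe3)2, THF, −78 °C) with F5, anti to the C4 substituent, should give 30.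

2. Step 10. Anti-selectivity or the sense of auxiliary control may be insufficient with the α-aryl imide, and retro-aldol cleavage or α-epimerisation may occur under the amine conditions. The fallback sets out from 5 (with 23 and 10) and comes back at 19, setting the aryl-bearing centre by the reliable boron syn-aldol and the carbinol centre by a separate reagent-controlled reduction. Acylation of 23 with 5 (as in step 4) gives the (4R)-N-arylacetyl oxazolidinone F6, the Bu2BOTf syn-aldol with 10 the (2R,3R)-adduct F7, and LiBH4 the (1R,2S)-diol F8. Primary-selective silylation (TBSCl, imidazole, 0 °C) gives the 3-O-TBS ether F9, Dess–Martin oxidation the (2S)-aryl ketone F10, and Corey–Bakshi–Shibata reduction (the enantiomer of 2-methyl-CBS-oxazaborolidine that gives the (1S) carbinol, BH3·SMe2, aryl group as the large substituent) the (1S,2S)-alcohol F11, which TBSOTf/2,6-lutidine converts into 19.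

3. Step 20. The hindered benzylic silyl ether may be cleaved incompletely, or the benzylic carbinol may ionise once the neighbouring ring-B phenol is free and close a second dihydrobenzofuran. The fallback sets out from 30 and comes back at 31, unmasking in two stages ordered by mechanism. HF·pyridine/pyridine in THF cleaves the three alkyl silyl ethers while every phenol, including the ring-B phenol that could cyclise, stays silylated, giving the tris(aryl silyl ether) triol F12. Bu4NF/AcOH (1:1) in THF at 0 °C, which removes only aryl silyl ethers under buffered conditions, then gives 31.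

Further compounds
F1 | step 19 | (2R)-2-{[3-{(1S,2S)-1,3-bis(TBSO)-1-[3-methoxy-4-(TBSO)phenyl]propan-2-yl}-5-methoxy-4-(TBSO)phenyl]methyl}butane-1,4-diol | OCC[C@@H](Cc1cc(OC)c(O[Si](C)(C)C(C)(C)C)c(c1)[C@@H](CO[Si](C)(C)C(C)(C)C)[C@H](O[Si](C)(C)C(C)(C)C)c1ccc(O[Si](C)(C)C(C)(C)C)c(OC)c1)CO
F2 | step 19 | (4R)-4-{[3-{(1S,2S)-1,3-bis(TBSO)-1-[3-methoxy-4-(TBSO)phenyl]propan-2-yl}-5-methoxy-4-(TBSO)phenyl]methyl}oxolan-2-one | O=C1C[C@@H](Cc2cc(OC)c(O[Si](C)(C)C(C)(C)C)c(c2)[C@@H](CO[Si](C)(C)C(C)(C)C)[C@H](O[Si](C)(C)C(C)(C)C)c2ccc(O[Si](C)(C)C(C)(C)C)c(OC)c2)CO1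
F3 | step 19 | (2S,3R)-7-methoxy-2-[3-methoxy-4-(TBSO)phenyl]-3-[(TBSO)methyl]-2,3-dihydro-1-benzofuran-5-carbaldehyde | O=Cc1cc(OC)c2c(c1)[C@H](CO[Si](C)(C)C(C)(C)C)[C@@H](c1ccc(O[Si](C)(C)C(C)(C)C)c(OC)c1)O2
F4 | step 19 | {(2S,3R)-7-methoxy-2-[3-methoxy-4-(TBSO)phenyl]-3-[(TBSO)methyl]-2,3-dihydro-1-benzofuran-5-yl}methanol | OCc1cc(OC)c2c(c1)[C@H](CO[Si](C)(C)C(C)(C)C)[C@@H](c1ccc(O[Si](C)(C)C(C)(C)C)c(OC)c1)O2
F5 | step 19 | (2S,3R)-5-(bromomethyl)-7-methoxy-2-[3-methoxy-4-(TBSO)phenyl]-3-[(TBSO)methyl]-2,3-dihydro-1-benzofuran | BrCc1cc(OC)c2c(c1)[C@H](CO[Si](C)(C)C(C)(C)C)[C@@H](c1ccc(O[Si](C)(C)C(C)(C)C)c(OC)c1)O2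
F6 | step 10 | (4R)-4-benzyl-3-{[5-bromo-3-methoxy-2-(TBSO)phenyl]acetyl}-1,3-oxazolidin-2-one | O=C(Cc1cc(Br)cc(OC)c1O[Si](C)(C)C(C)(C)C)N1C(=O)OC[C@H]1Cc1ccccc1
F7 | step 10 | (4R)-4-benzyl-3-{(2R,3R)-2-[5-bromo-3-methoxy-2-(TBSO)phenyl]-3-hydroxy-3-[3-methoxy-4-(TBSO)phenyl]propanoyl}-1,3-oxazolidin-2-one | O=C(N1C(=O)OC[C@H]1Cc1ccccc1)[C@H](c1cc(Br)cc(OC)c1O[Si](C)(C)C(C)(C)C)[C@@H](O)c1ccc(O[Si](C)(C)C(C)(C)C)c(OC)c1
F8 | step 10 | (1R,2S)-2-[5-bromo-3-methoxy-2-(TBSO)phenyl]-1-[3-methoxy-4-(TBSO)phenyl]propane-1,3-diol | OC[C@H](c1cc(Br)cc(OC)c1O[Si](C)(C)C(C)(C)C)[C@@H](O)c1ccc(O[Si](C)(C)C(C)(C)C)c(OC)c1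
F9 | step 10 | (1R,2S)-2-[5-bromo-3-methoxy-2-(TBSO)phenyl]-1-[3-methoxy-4-(TBSO)phenyl]-3-(TBSO)propan-1-ol | CC(C)(C)[Si](C)(C)OC[C@H](c1cc(Br)cc(OC)c1O[Si](C)(C)C(C)(C)C)[C@@H](O)c1ccc(O[Si](C)(C)C(C)(C)C)c(OC)c1
F10 | step 10 | (2S)-2-[5-bromo-3-methoxy-2-(TBSO)phenyl]-1-[3-methoxy-4-(TBSO)phenyl]-3-(TBSO)propan-1-one | CC(C)(C)[Si](C)(C)OC[C@H](c1cc(Br)cc(OC)c1O[Si](C)(C)C(C)(C)C)C(=O)c1ccc(O[Si](C)(C)C(C)(C)C)c(OC)c1
F11 | step 10 | (1S,2S)-2-[5-bromo-3-methoxy-2-(TBSO)phenyl]-1-[3-methoxy-4-(TBSO)phenyl]-3-(TBSO)propan-1-ol | CC(C)(C)[Si](C)(C)OC[C@H](c1cc(Br)cc(OC)c1O[Si](C)(C)C(C)(C)C)[C@H](O)c1ccc(O[Si](C)(C)C(C)(C)C)c(OC)c1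
F12 | step 20 | tris(aryl TBS ether) of 31 with the three aliphatic hydroxyl groups free | COc1cc([C@@H](O)[C@H](CO)c2cc(C[C@H]3COC(=O)[C@@H]3Cc3cc(OC)c4c(c3)[C@H](CO)[C@@H](c3ccc(O[Si](C)(C)C(C)(C)C)c(OC)c3)O4)cc(OC)c2O[Si](C)(C)C(C)(C)C)ccc1O[Si](C)(C)C(C)(C)C
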